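A small charge of Ym, 0.05 mol% of the Rx or 5.00 × 10⁻⁵ M, has to make Gy while Rx also pairs with itself to Zo.

| setting | ochre | amber | teal | violet |
|---|---|---|---|---|
| Rx | 0.10 M (fed, over 4.80 h) | 0.10 M | 0.10 M | 0.10 M |
| Wa | 1.10 equiv | 1.10 equiv | 1.10 equiv (fed, over 4.80 h) | 1.10 equiv |
| Ym | 0.05 mol% | 0.05 mol% | 0.05 mol% | 0.05 mol% |
| time | 6.0 h |  | 6.0 h | 6.0 h |
| remark | all but Rx at the start; Rx goes in evenly over 4.80 h, the run ends at 6.0 h | one stirred flow tank at steady state, fed with the mixture as stated, mean residence time 6.0 h | all but Wa at the start; Wa goes in evenly over 4.80 h, the run ends at 6.0 h | everything together in a closed stirred flask, run for 6.0 h |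

    2 Rx → Zo (k1 = 0.031 L mol⁻¹ s⁻¹)
    Rx + Gy → Rx.Gy (k2 = 0.0056 L mol⁻¹ s⁻¹)
    Rx + Ym ⇌ Rx.Ym (K3 = 5.3 L mol⁻¹, k3 = 360 L mol⁻¹ s⁻¹)
    Wa.Rx.Ym → Ym + Gy (k4 = 5.4 s⁻¹)
    Wa + Rx.Ym ⇌ Wa.Rx.Ym (K5 = 3.8 L mol⁻¹, k5 = 460 L mol⁻¹ s⁻¹)

- in percentages every species weighs as the Rx in it: one Rx.Gy or Zo counts as two
- for a step with 2 of a species take k times the square, and two of it per event
- the stated concentrations are those of everything mixed, before any reaction; amounts are the same in each set-up
- the feed brings no volume worth counting
- run time (ochre): 6.0 h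

* the set-up with the highest amount of Gy at the outlet or at the end, in percent of the Rx put in ("none" if the first two lie within 2 percentage points) (ochre / amber / teal / violet / none)
* amount of Gy at the outlet or at the end, in percent of the Rx put in, ochre
* amount of Gy at the outlet or at the end, in percent of the Rx put in, amber
* amount of Gy at the outlet or at the end, in percent of the Rx put in, teal
* amount of Gy at the outlet or at the end, in percent of the Rx put in, violet

My reckoning sets two concentrations against each other. Per Rx, dimerisation runs at twice its rate constant times c(Rx), so it quickens as c(Rx) climbs. The enzyme, while Ym stays nearly free, is pseudo-first-order in Rx. Wa.Rx.Ym falls back 22.4 times faster than it goes on, so at c(Wa) = 0.110 M there stand 0.400 of it per Rx.Ym. The leak to Gy is then 2.16 s⁻¹, smaller than the return to Rx and Ym at 67.9 s⁻¹, and the enzyme's constant comes to 5.55 × 10⁻⁴ s⁻¹.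

Setting the two per-Rx rates equal gives c*, the crossover concentration at which Gy and Zo take Rx equally, 0.00895 M. While Ym stays nearly free, the share of reacting Rx that becomes Gy is c*/(c* + c(Rx)), counted before any Gy goes on to Rx.Gy, and c* follows c(Wa) nearly in proportion.

In ochre the feed holds c(Rx) near 0.00617 M, lower than c*, so the share at full Wa is 59.2%. Violet starts at 0.10 M, higher than c*, and there Ym is not nearly free: counting Rx.Ym and Wa.Rx.Ym, 58.2% of it stands free at the start, so the enzyme's constant is scaled by that part and violet's share at the start is 4.95%. Teal starts without Wa, so its c* starts at nothing. My order is ochre, violet, teal; amber I did not reckon.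

The forecast chose ochre, on the ground that “keeping Rx low is what matters”.

| Flask | Forecast | Range | Simulation |
|---|---|---|---|
| ochre | 34% | 31% to 37% | 33.4% |
| amber | 24.2% | 22.5% to 26% | 24.3% |
| teal | 3.7% | 3% to 4.5% | 3.42% |
| violet | 16.3% | 15% to 17.8% | 15.9% |

The simulation gives ochre as best.

In ochre at 3.00 h, c(Rx) reads 0.00628 M against a c* of 0.00662 M scaled to the 74.0% of Wa still there, and the two rates agree with it, Gy forming at 2.49 × 10⁻⁶ M s⁻¹ and Rx going to Zo at 2.44 × 10⁻⁶ M s⁻¹. Violet, which began at 11.2 times its c*, ends with 80.5% of the Rx as Zo, against 40.7% in ochre.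

Its constants come from no measurement; the rest is arithmetic.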